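Numbering (polyketide chain): C1 lactone C=O, C2 (Me), C3 (OAc), C4 (quaternary, Me), C5 (lactone O), C6 (Me), C7 (acyloxy), C8 (Me), C9; ring A = tetrahydropyran (O, C4–C8), ring B = δ-lactone (O, C1–C5).
Last disconnections: the (Z)-4-oxodec-2-enoate at O–C7 (Still–Gennari olefination of a C7 phosphonoacetate with 2-oxooctanal) and ring B (Dieckmann closure of a C5 propanoate onto a C3 ester, then cis-hydrogenation of the enolised β-keto lactone to set C2 and C3).
Key disconnection: ring A is opened at C7–C8 and O–C4; both bonds form in one operation by a nitro-aldol (Henry)/hemiketalisation cascade between acetaldehyde (C8, C9, ring oxygen) and γ-nitro ketone 5, in which C7 is a nitro-bearing carbon and C4 a ketone carbonyl.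
Enabling feature: in ring A the ring oxygen lies between C8(H)Me and the fully substituted C4, which sits where an anomeric carbon would, C7 carries oxygen (so it can be a nitronate carbon, later C=O, then C–OH), and the groups at C5, C6, C7, C8 are all equatorial with only the C4 methyl axial; a reversible cascade therefore converges on the right ring A and the axial methyl later replaces the anomeric hydroxyl.
Precursor 5 comes in one step from 2,2-dimethyl-1,3-dioxan-5-one (C3–C5, both oxygens held in a temporary dioxane ring) and (E)-1-nitropropene (C6, C7); ring order: temporary dioxane, ring A (step 3), ring B (step 13).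
Key step: step 3

Remark: acid 25 is taken to be a purchasable reagent, and fluoride 9 may form as either C4 epimer, which is immaterial because both ionise to the same oxocarbenium ion in step 5.

Step 1
Reactants: 1 1-nitropropan-2-ol
Product: 3 (E)-1-nitroprop-1-ene, via 1-nitropropan-2-yl methanesulfonate 2 (not isolated)
Conditions: MsCl, Et3N (2.2 equiv), CH2Cl2, −20 → 0 °C
Reagents that add atoms: none
Why: Mesylation followed by amine-induced E1cB elimination (dehydration of a nitro-aldol) should give the conjugated (E)-nitroalkene, the more stable alkene isomer.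

Step 2
Reactants: 3 (E)-1-nitroprop-1-ene; 4 2,2-dimethyl-1,3-dioxan-5-one
Product: 5 (4S)-2,2-dimethyl-4-[(2R)-1-nitropropan-2-yl]-1,3-dioxan-5-one
Conditions: (S)-1-(pyrrolidin-2-ylmethyl)pyrrolidine (15 mol %), CF3CO2H (15 mol %), CHCl3, 0 °C
Reagents that add atoms: none
Why: Enamine-catalysed asymmetric Michael addition: the dioxanone enamine adds to the nitroalkene through an acyclic synclinal transition state in which the protonated side-chain amine of the (S)-catalyst binds the nitro group, which should set C5 (S) and C6 (R) in the syn relationship.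

Step 3
Reactants: 5 γ-nitro ketone; 6 acetaldehyde
Product: 8 nitro hemiketal (ring A closed), via open-chain nitro aldol adduct 7 (not isolated)
Conditions: Et3N (0.3 equiv), THF, 0 → 25 °C, 24 h (equilibrating; acetaldehyde in excess, sealed vessel)
Reagents that add atoms: none
Why: Et3N generates the nitronate of 5, which adds reversibly to acetaldehyde (Henry reaction) to form C7–C8, and the new C8 hydroxyl then adds to the electrophilic dioxanone carbonyl to form O–C4 as a six-membered hemiketal, an addition cascade in which every atom of both partners is kept. The closest known reaction type is the domino nitro-aldol/hemiketalisation used to make nitro-tetrahydropyranols and nitro sugars. Ring A closes in the 6-exo-trig mode (oxygen onto the ketone carbon). C7 and C8 are set under thermodynamic control, because retro-Henry reaction and nitronate epimerisation funnel the material into the chair with nitro, both methyls and the C5 oxygen equatorial; C4 is set by the anomeric preference for an axial hydroxyl, which also gives the trans fusion to the dioxane. The step needs the nitronate, not a ketone enolate, to attack acetaldehyde and needs the cyclic form to be favoured; the large acidity gap between nitroalkane and ketone and the activated α,α'-dioxygenated carbonyl secure both. Base-induced epimerisation at C5 of the open-chain ketone should correct itself, since only the C5 configuration set in step 2 lets all four ring-A substituents sit equatorial beside the fixed C6 centre.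

Step 4
Reactants: 8 nitro hemiketal
Product: 9 anomeric (ketosyl) fluoride
Conditions: DAST (1.3 equiv), CH2Cl2, −40 → 0 °C
Reagents that add atoms: DAST (diethylaminosulfur trifluoride), CCN(CC)S(F)(F)F
Why: Deoxyfluorination of the anomeric hydroxyl with DAST, the standard route to glycosyl fluorides, should give the ketosyl fluoride and so lock ring A against ring opening and retro-Henry reaction.

Step 5
Reactants: 9 anomeric fluoride
Product: 10 C4-methyl nitro compound
Conditions: AlMe3 (4 equiv), toluene, −20 → 0 °C
Reagents that add atoms: trimethylaluminium, C[Al](C)C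
Why: C-Glycosylation of a glycosyl fluoride with trimethylaluminium: aluminium abstracts fluoride and methyl adds to the ring-A oxocarbenium ion along the axial trajectory enforced by the trans-fused dioxane, which should place the C4 methyl axial and cis to the C5 oxygen.

Step 6
Reactants: 10 C4-methyl nitro compound
Product: 12 C7 ketone, via potassium nitronate 11 (not isolated)
Conditions: KOt-Bu (1.05 equiv), THF, −78 → −40 °C; then dimethyldioxirane (acetone solution), −78 → 0 °C
Reagents that add atoms: dimethyldioxirane, CC1(C)OO1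
Why: Oxidative Nef reaction: the nitronate is oxygenated at carbon by dimethyldioxirane to give the C7 ketone under conditions that spare the acetonide, and the now epimerisable C6 and C8 methyls stay equatorial.

Step 7
Reactants: 12 C7 ketone
Product: 13 C7 alcohol
Conditions: NaBH4, MeOH, −40 °C
Reagents that add atoms: none
Why: Ketone reduction by a small hydride: axial attack at C7 (the only syn-axial partners are H-5 and the ring oxygen) should give the equatorial alcohol, which is the C7 configuration of the target.

Step 8
Reactants: 13 C7 alcohol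
Product: 14 C7 TBS ether
Conditions: TBSOTf, 2,6-lutidine, CH2Cl2, 0 °C
Reagents that add atoms: tert-butyldimethylsilyl trifluoromethanesulfonate, CC(C)(C)[Si](C)(C)OS(=O)(=O)C(F)(F)F
Why: Silyl triflate silylation of the hindered secondary alcohol gives a TBS ether that should survive the acid, base and hydrogenation of steps 9 to 15.

Step 9
Reactants: 14 C7 TBS ether
Product: 15 diol
Conditions: AcOH/H2O/THF (3:1:1), 25 → 40 °C
Reagents that add atoms: none
Why: Acid-catalysed hydrolysis of the isopropylidene acetal frees the C5 and C3 hydroxyls, the secondary TBS ether flanked by two methyl-bearing carbons being cleaved far more slowly in aqueous acetic acid.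

Step 10
Reactants: 15 diol
Product: 17 hydroxy acid, via hydroxy aldehyde 16 (not isolated)
Conditions: TEMPO (0.2 equiv), PhI(OAc)2 (2.5 equiv), MeCN/H2O (1:1), 25 °C
Reagents that add atoms: water, O
Why: TEMPO/PhI(OAc)2 oxidation is selective for the primary alcohol and in aqueous acetonitrile carries the aldehyde (as its hydrate) on to the acid, leaving the secondary C5 hydroxyl untouched.

Step 11
Reactants: 17 hydroxy acid
Product: 18 hydroxy methyl ester
Conditions: MeI, KHCO3, DMF, 25 °C
Reagents that add atoms: iodomethane, CI
Why: Carboxylate O-alkylation (SN2 on iodomethane) under weak base esterifies the acid without touching the hindered secondary alcohol.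

Step 12
Reactants: 18 hydroxy methyl ester
Product: 19 C5 propanoate
Conditions: propanoic anhydride, Et3N, DMAP (0.3 equiv), CH2Cl2, 25 °C
Reagents that add atoms: propanoic anhydride, CCC(=O)OC(=O)CC
Why: DMAP-catalysed acylation of the C5 hydroxyl installs the propanoate that supplies C1 and C2 of ring B.

Step 13
Reactants: 19 C5 propanoate
Product: 21 enolised β-keto lactone (ring B closed), via lithium enolate 20 (not isolated)
Conditions: LiN(SiMe3)2 (2.5 equiv), THF, −78 → 0 °C; then aqueous HCl (1 mol/L)
Reagents that add atoms: none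
Why: Dieckmann condensation: the propanoate enolate attacks the non-enolisable C3 methyl ester (6-exo-trig) and loss of methoxide gives the β-keto lactone as its stabilised enolate, as in known routes to 3-alkyl-4-hydroxy-5,6-dihydropyran-2-ones.

Step 14
Reactants: 21 enolised β-keto lactone
Product: 22 hydroxy lactone
Conditions: H2 (50 bar), Rh/Al2O3 (5 wt %), EtOAc, 25 °C
Reagents that add atoms: none
Why: Heterogeneous cis-hydrogenation of an enolised β-keto lactone, known for 3-alkyl-4-hydroxy-5,6-dihydropyran-2-ones, should add both hydrogens from the face opposite the axial C4 methyl and so set the C2 methyl and C3 hydroxyl cis to each other and to that methyl.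

Step 15
Reactants: 22 hydroxy lactone
Product: 23 C3 acetate
Conditions: Ac2O, pyridine, DMAP (cat.), CH2Cl2, 0 → 25 °C
Reagents that add atoms: acetic anhydride, CC(=O)OC(C)=O
Why: Acetylation of the secondary C3 hydroxyl under mild nucleophilic catalysis at low temperature, chosen to avoid epimerisation at C2 and β-elimination.

Step 16
Reactants: 23 C3 acetate
Product: 24 C7 alcohol
Conditions: HF·pyridine, THF, 0 → 25 °C
Reagents that add atoms: none
Why: Fluoride cleavage of the silyl ether with HF·pyridine, conditions that leave the lactone, the acetate and the C2 stereocentre intact.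

Step 17
Reactants: 24 C7 alcohol; 25 [bis(2,2,2-trifluoroethoxy)phosphoryl]acetic acid
Product: 26 C7 phosphonoacetate
Conditions: N,N'-dicyclohexylcarbodiimide, DMAP (cat.), CH2Cl2, 0 → 25 °C
Reagents that add atoms: none
Why: Carbodiimide-mediated (Steglich) esterification of the equatorial C7 alcohol with the phosphonoacetic acid gives the phosphonate needed for a Z-selective olefination.

Step 18
Reactants: 27 octane-1,2-diol
Product: 29 2-oxooctanal, via 1-hydroxyoctan-2-one 28 (not isolated)
Conditions: IBX (3 equiv), EtOAc, 75 °C; used crude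
Reagents that add atoms: none
Why: IBX oxidises 1,2-diols to 1,2-dicarbonyl compounds without C–C cleavage, which should give the α-keto aldehyde for direct use.

Step 19
Reactants: 26 C7 phosphonoacetate; 29 2-oxooctanal
Product: 31 botcinin J, via potassium phosphonate carbanion 30 (not isolated)
Conditions: KN(SiMe3)2 (1.0 equiv), 18-crown-6 (3 equiv), THF, −78 °C; then 29, −78 °C
Reagents that add atoms: none
Why: Still–Gennari olefination: the potassium anion of the bis(trifluoroethyl) phosphonate adds to the aldehyde carbonyl of 29 (more electrophilic than its ketone) and fast, irreversible elimination should give the (Z)-enoate, the phosphonate being far more acidic than the lactone and acetate α-protons.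

Compound list
1 | 1-nitropropan-2-ol (racemic) | CC(O)C[N+](=O)[O-] | starting material
2 | 1-nitropropan-2-yl methanesulfonate (racemic, formed in situ) | CC(OS(C)(=O)=O)C[N+](=O)[O-] | intermediate
3 | (E)-1-nitroprop-1-ene | C/C=C/[N+](=O)[O-] | intermediate
4 | 2,2-dimethyl-1,3-dioxan-5-one | CC1(C)OCC(=O)CO1 | starting material
5 | (4S)-2,2-dimethyl-4-[(2R)-1-nitropropan-2-yl]-1,3-dioxan-5-one | [O-][N+](=O)C[C@@H](C)[C@@H]1OC(C)(C)OCC1=O | intermediate
6 | acetaldehyde | CC=O | starting material
7 | (4S)-4-[(2R,3R,4S)-4-hydroxy-3-nitropentan-2-yl]-2,2-dimethyl-1,3-dioxan-5-one (formed in situ) | O[C@@H](C)[C@H]([N+](=O)[O-])[C@@H](C)[C@@H]1OC(C)(C)OCC1=O | intermediate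
8 | nitro hemiketal, (4R,5S,6R,7R,8S): ring A chair with axial 4-OH, equatorial 6-Me, 7-NO2 and 8-Me, trans-fused at C4–C5 to a 2,2-dimethyl-1,3-dioxane joining O-5 and O-3 (C3 as CH2) | [O-][N+](=O)[C@@H]1[C@@H](C)[C@@H]2OC(C)(C)OC[C@@]2(O)O[C@H]1C | intermediate
9 | anomeric fluoride of 8, drawn as the axial (4S,5S,6R,7R,8S) fluoride | [O-][N+](=O)[C@@H]1[C@@H](C)[C@@H]2OC(C)(C)OC[C@@]2(F)O[C@H]1C | intermediate
10 | C4-methyl nitro compound, (4R,5S,6R,7R,8S): as 8 with axial 4-Me in place of OH | [O-][N+](=O)[C@@H]1[C@@H](C)[C@@H]2OC(C)(C)OC[C@@]2(C)O[C@H]1C | intermediate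
11 | potassium nitronate of 10, (4R,5S,6R,8S) (formed in situ) | [K+].[O-][N+]([O-])=C1[C@@H](C)[C@@H]2OC(C)(C)OC[C@@]2(C)O[C@H]1C | intermediate
12 | C7 ketone, (4R,5S,6S,8S): 6-Me and 8-Me equatorial, acetonide retained | O=C1[C@@H](C)[C@@H]2OC(C)(C)OC[C@@]2(C)O[C@H]1C | intermediate
13 | C7 alcohol, (4R,5S,6R,7R,8S): equatorial 7-OH | O[C@@H]1[C@@H](C)[C@@H]2OC(C)(C)OC[C@@]2(C)O[C@H]1C | intermediate
14 | C7 tert-butyldimethylsilyl ether of 13, (4R,5S,6S,7R,8S) | CC(C)(C)[Si](C)(C)O[C@@H]1[C@@H](C)[C@@H]2OC(C)(C)OC[C@@]2(C)O[C@H]1C | intermediate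
15 | diol, (4R,5S,6S,7R,8S): ring A with equatorial 4-CH2OH, axial 4-Me, 5-OH, 6-Me, 7-OTBS, 8-Me | CC(C)(C)[Si](C)(C)O[C@@H]1[C@@H](C)[C@H](O)[C@@](C)(CO)O[C@H]1C | intermediate
16 | hydroxy aldehyde (4-CHO in place of 4-CH2OH), (4S,5S,6S,7R,8S) (formed in situ) | CC(C)(C)[Si](C)(C)O[C@@H]1[C@@H](C)[C@H](O)[C@@](C)(C=O)O[C@H]1C | intermediate
17 | hydroxy acid (4-CO2H), (4S,5S,6S,7R,8S) | CC(C)(C)[Si](C)(C)O[C@@H]1[C@@H](C)[C@H](O)[C@@](C)(C(=O)O)O[C@H]1C | intermediate
18 | hydroxy methyl ester (4-CO2Me), (4S,5S,6S,7R,8S) | CC(C)(C)[Si](C)(C)O[C@@H]1[C@@H](C)[C@H](O)[C@@](C)(C(=O)OC)O[C@H]1C | intermediate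
19 | C5 propanoate of 18, (4S,5S,6S,7R,8S) | CC(C)(C)[Si](C)(C)O[C@@H]1[C@@H](C)[C@H](OC(=O)CC)[C@@](C)(C(=O)OC)O[C@H]1C | intermediate
20 | lithium enolate of 21 (formed in situ) | [Li+].CC(C)(C)[Si](C)(C)O[C@@H]1[C@@H](C)[C@@H]2OC(=O)C(C)=C([O-])[C@@]2(C)O[C@H]1C | intermediate
21 | enolised β-keto lactone, (4S,5S,6S,7R,8S): ring B with C2=C3 enol (3-OH, 2-Me), trans-fused to ring A | CC(C)(C)[Si](C)(C)O[C@@H]1[C@@H](C)[C@@H]2OC(=O)C(C)=C(O)[C@@]2(C)O[C@H]1C | intermediate
22 | hydroxy lactone, (2R,3S,4R,5S,6S,7R,8S): 2-Me, 3-OH and 4-Me mutually cis on ring B, 7-OTBS | CC(C)(C)[Si](C)(C)O[C@@H]1[C@@H](C)[C@@H]2OC(=O)[C@H](C)[C@H](O)[C@@]2(C)O[C@H]1C | intermediate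
23 | C3 acetate of 22, (2R,3S,4S,5S,6S,7R,8S) | CC(C)(C)[Si](C)(C)O[C@@H]1[C@@H](C)[C@@H]2OC(=O)[C@H](C)[C@H](OC(C)=O)[C@@]2(C)O[C@H]1C | intermediate
24 | C7 alcohol (silyl group removed), (2R,3S,4S,5S,6R,7R,8S) | O[C@@H]1[C@@H](C)[C@@H]2OC(=O)[C@H](C)[C@H](OC(C)=O)[C@@]2(C)O[C@H]1C | intermediate
25 | [bis(2,2,2-trifluoroethoxy)phosphoryl]acetic acid | OC(=O)CP(=O)(OCC(F)(F)F)OCC(F)(F)F | starting material
26 | C7 [bis(2,2,2-trifluoroethoxy)phosphoryl]acetate of 24, (2R,3S,4S,5S,6R,7R,8S) | FC(F)(F)COP(=O)(CC(=O)O[C@@H]1[C@@H](C)[C@@H]2OC(=O)[C@H](C)[C@H](OC(C)=O)[C@@]2(C)O[C@H]1C)OCC(F)(F)F | intermediate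
27 | octane-1,2-diol (racemic) | CCCCCCC(O)CO | starting material
28 | 1-hydroxyoctan-2-one (formed in situ) | CCCCCCC(=O)CO | intermediate
29 | 2-oxooctanal | CCCCCCC(=O)C=O | intermediate
30 | potassium salt of the phosphonate carbanion of 26 (formed in situ) | [K+].FC(F)(F)COP(=O)([CH-]C(=O)O[C@@H]1[C@@H](C)[C@@H]2OC(=O)[C@H](C)[C@H](OC(C)=O)[C@@]2(C)O[C@H]1C)OCC(F)(F)F | intermediate
31 | botcinin J, (2R,3S,4S,5S,6R,7R,8S), 3-acetate, 7-[(2Z)-4-oxodec-2-enoate] | CCCCCCC(=O)/C=C\C(=O)O[C@@H]1[C@@H](C)[C@@H]2OC(=O)[C@H](C)[C@H](OC(C)=O)[C@@]2(C)O[C@H]1C | target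

Total step count: 19. Longest linear sequence: 18 steps (steps 1 to 17, then 19); step 18 is a one-step side branch.

Steps most likely to fail

1. Step 5 (methyl transfer to the anomeric carbon). The fluoride is flanked by two oxygen-bearing carbons and held in a trans-fused bicycle, so ionisation may be slow; methyl transfer could then lose out to Lewis-acid opening of the acetonide or to ring opening of ring A.

2. Step 14 (cis-hydrogenation of the enol). The tetrasubstituted enol double bond next to the quaternary C4 may resist reduction, may be reduced from both faces, or may suffer hydrogenolysis of the enol C–O bond. The fallback sets out from 15 and builds C1–C3 by allylboration instead. TEMPO/PhI(OAc)2 in dry CH2Cl2 stops at the hydroxy aldehyde 16, now isolated. Reagent-controlled crotylboration with (E)-crotyldiisopinocampheylborane of the enantiomeric series that adds to the Si face (closed chair transition state, anti) should give the homoallylic diol F1. Ozonolysis with reductive work-up (O3, then PPh3) gives the lactol F2, and Ag2CO3 on Celite oxidises the lactol selectively, which comes back to the route at 22.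

3. Step 19 (Z-selective olefination). Partial Z-to-E isomerisation of the ene-dione, or base-induced β-elimination of acetate and epimerisation at C2, may erode the last step.

Further compounds
F1 | step 14 | homoallylic diol from anti-crotylation of 16 (vinyl in place of C1; C2, C3 and ring A configured as in 22) | C=C[C@H](C)[C@H](O)[C@@]1(C)O[C@@H](C)[C@H](O[Si](C)(C)C(C)(C)C)[C@@H](C)[C@@H]1O
F2 | step 14 | bicyclic lactol (C1 hemiacetal, mixture of anomers; otherwise as 22) | CC(C)(C)[Si](C)(C)O[C@@H]1[C@@H](C)[C@@H]2OC(O)[C@H](C)[C@H](O)[C@@]2(C)O[C@H]1C
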